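**Retrosynthetic overview**

1. Numbering (longipinane) and rings. C1 is the ring ketone and C2=C3 the enone, with C3 carrying methyl C12. C4 and C11 are the cyclobutane CH next to C3 and to C1, and C5 is the cyclobutane CH bearing C6 (CMe2). C7 is CH–O-angeloyl, C8 is CH–O-isobutyryl, C9 is CH2 and C10 is the quaternary C–CH3. Ring A is the cyclohexenone C1–C2–C3–C4–C10–C11, ring B the cyclobutane C4–C5–C11–C10, ring C the seven-membered ring C4–C5–C6–C7–C8–C9–C10.
2. Disconnections. The C7 ester comes from acylation and the C8 ester from SN2 opening of a 7,8-epoxide by isobutyric acid. Ring B is cut at C5–C11 (4-exo-tet α′-alkylation of the ring A enone by a C5 mesylate). Ring C is cut at C7=C8 (ring-closing metathesis). Ring A is cut at C2–C3 and C4–C10 (Diels–Alder reaction of a 2-silyloxydiene with an allenyl ketone, two achiral acyclic fragments of 8 and 9 carbons).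
3. Enabling feature. With the C5–C11 bond of ring B opened, ring A is a Diels–Alder retron. C11=C1(O)–C2 together with C10 is a 2-silyloxydiene that already carries the C10 methyl and C9. C3=C4 is the conjugated bond of an allenyl ketone whose carbonyl carbon is C5 and whose second double bond (C3=C12) stores the enone unsaturation.
4. Ring order: A (step 5), C (step 6), B (step 10). The C5 carbonyl first activates the dienophile, then as a carbinol directs the epoxidation of C7=C8, and finally leaves as mesylate when C11 attacks.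

Key step: step 5

Assumption: the (S)-configured oxazaborolidinium is taken to shield the face of the bound allenyl ketone that leads to the cycloadduct as drawn (α-C–H···O binding model); the mirror-image catalyst is used if the opposite sense is found.

Step 1
Reactants: 1 pent-1-en-4-yne
Product: 3 (E)-4-methylhepta-3,6-dien-2-one, via alkenylalane 2 (not isolated)
Conditions: Me3Al (2 equiv), Cp2ZrCl2 (20 mol%), CH2Cl2, 0 °C to rt; then AcCl, Pd(PPh3)4 (5 mol%), THF, 0 °C to rt
Reagents that add atoms: trimethylaluminium (C[Al](C)C); acetyl chloride (CC(=O)Cl)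
Why: Zirconium-catalysed Negishi carboalumination adds CH3 and Al syn across the terminal alkyne and the palladium-catalysed acylation of the alkenylalane goes with retention, so the allyl-bearing arm should end trans to the acetyl group (E).

Step 2
Reactants: 3 (E)-4-methylhepta-3,6-dien-2-one
Product: 5 (E)-[(4-methylhepta-1,3,6-trien-2-yl)oxy]tri(propan-2-yl)silane, via lithium dienolate 4 (not isolated)
Conditions: LiN(iPr)2, THF, −78 °C; then iPr3SiOTf, −78 to 0 °C
Reagents that add atoms: triisopropylsilyl trifluoromethanesulfonate (CC(C)[Si](C(C)C)(C(C)C)OS(=O)(=O)C(F)(F)F)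
Why: Kinetic α′-deprotonation of the methyl ketone followed by O-silylation gives the cross-conjugated 2-silyloxy-1,3-diene without touching the enone geometry.

Step 3
Reactants: 6 2,2-dimethylbut-3-enoic acid
Product: 8 N-methoxy-N,2,2-trimethylbut-3-enamide, via acid chloride 7 (not isolated)
Conditions: (COCl)2, DMF (cat.), CH2Cl2, 0 °C to rt; then MeNH(OMe)·HCl, Et3N, 0 °C
Reagents that add atoms: N,O-dimethylhydroxylamine hydrochloride (CNOC.Cl)
Why: Acid chloride formation and aminolysis is the standard route to the Weinreb amide of a hindered α-quaternary acid.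

Step 4
Reactants: 8 N-methoxy-N,2,2-trimethylbut-3-enamide
Product: 10 5,5-dimethylhepta-1,2,6-trien-4-one, via alkynyl ketone 9 (not isolated)
Conditions: HC≡CCH2MgBr, Et2O, −78 to 0 °C; aq. NH4Cl; then Et3N (cat.), CH2Cl2, rt
Reagents that add atoms: propargylmagnesium bromide (C#CC[Mg]Br)
Why: The allenyl Grignard reagent adds once to the Weinreb amide by SE2′ to give the β,γ-alkynyl ketone, and a base-catalysed prototropic shift should convert it into the conjugated allenyl ketone.

Step 5
Reactants: 5 (E)-[(4-methylhepta-1,3,6-trien-2-yl)oxy]tri(propan-2-yl)silane; 10 5,5-dimethylhepta-1,2,6-trien-4-one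
Product: 11 1-[(1R,2S)-2-methyl-6-methylidene-2-(prop-2-en-1-yl)-4-{[tri(propan-2-yl)silyl]oxy}cyclohex-3-en-1-yl]-2,2-dimethylbut-3-en-1-one
Conditions: (S)-diphenylprolinol-derived B-(o-tolyl)oxazaborolidine·HNTf2 (20 mol%), CH2Cl2, −78 to −40 °C
Reagents that add atoms: none
Why: The oxazaborolidinium cation binds the ketone oxygen of 10 and activates its conjugated C3=C4 bond, and diene 5 adds in an endo, asynchronous concerted [4+2] cycloaddition (Diels–Alder) in which C2–C3 bonding runs ahead of C4–C10 bonding. The closest known reaction type is the oxazaborolidinium-catalysed enantioselective Diels–Alder reaction of 2-silyloxy-1,3-dienes with α,β-unsaturated ketones, together with Lewis-acid-promoted cycloadditions of 4,4-disubstituted 2-silyloxydienes that create quaternary carbons. The cyclohexene ring (future ring A) closes in the suprafacial [4+2] mode. C10 (quaternary) and C4 are set relative to each other by the endo transition state and the E geometry of the diene, which puts the allyl group outside and therefore cis to the acyl group on C4, and their absolute configuration is set by the catalyst face. The step needs regioselectivity (nucleophilic CH2 terminus C2 to the electrophilic central allene carbon C3), periselectivity for the conjugated C=C of the allene, and endo selectivity; these are secured by the silyloxy group, by the fact that only C3=C4 is conjugated with the carbonyl, and by the small exo hydrogen on C4 facing the inside methyl of the diene.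

Step 6
Reactants: 11 Diels–Alder adduct (name as in step 5)
Product: 12 (4R,10S)-1-{[tri(propan-2-yl)silyl]oxy}-5,11-secolongipina-1(11),3(12),7-trien-5-one
Conditions: second-generation Grubbs catalyst (5 mol%), CH2Cl2 (5 mM), 40 °C
Reagents that add atoms: none
Why: Ring-closing metathesis of the allyl group on C10 and the vinyl group on C6, which are cis on the cyclohexene, should close ring C with help from the C6 gem-dimethyl group, while closure from the allyl side onto the exocyclic methylene would give a bridgehead alkene and is excluded.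

Step 7
Reactants: 12 (4R,10S)-1-{[tri(propan-2-yl)silyl]oxy}-5,11-secolongipina-1(11),3(12),7-trien-5-one
Product: 15 (4S,5S,10S)-5-hydroxy-5,11-secolongipina-2,7-dien-1-one, via triisopropylsilyl enol ether alcohol 13 (not isolated), via exo-methylene hydroxy ketone 14 (not isolated)
Conditions: Li, NH3(l), THF, EtOH, −78 °C; NH4Cl; then 2 M HCl, THF, rt
Reagents that add atoms: none
Why: Dissolving-metal reduction of the C5 ketone (C1 stays masked as silyl enol ether) should give the thermodynamically preferred alcohol, trans to the vicinal C4–C3 bond, and the acid step hydrolyses the enol ether and moves the exocyclic alkene into conjugation as in the hydrolysis of Birch-type dienol ethers.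

Step 8
Reactants: 15 (4S,5S,10S)-5-hydroxy-5,11-secolongipina-2,7-dien-1-one
Product: 16 (4S,5S,7S,8R,10S)-7,8-epoxy-5-hydroxy-5,11-secolongipin-2-en-1-one
Conditions: VO(acac)2 (5 mol%), t-BuOOH, CH2Cl2, 0 °C to rt
Reagents that add atoms: tert-butyl hydroperoxide (CC(C)(C)OO)
Why: Vanadium-catalysed hydroxyl-directed epoxidation should deliver oxygen to C7=C8 syn to the homoallylic C5 hydroxyl, which is also the convex face of the cis-fused bicycle, and leave the electron-poor enone untouched.

Step 9
Reactants: 16 (4S,5S,7S,8R,10S)-7,8-epoxy-5-hydroxy-5,11-secolongipin-2-en-1-one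
Product: 17 (4S,5S,7S,8R,10S)-7,8-epoxy-1-oxo-5,11-secolongipin-2-en-5-yl methanesulfonate
Conditions: MsCl, Et3N, CH2Cl2, 0 °C
Reagents that add atoms: methanesulfonyl chloride (CS(=O)(=O)Cl)
Why: Sulfonylation through sulfene converts the hindered secondary alcohol into the leaving group with retention at C5.

Step 10
Reactants: 17 (4S,5S,7S,8R,10S)-7,8-epoxy-1-oxo-5,11-secolongipin-2-en-5-yl methanesulfonate
Product: 19 (4R,5S,7S,8R,10R,11R)-7,8-epoxylongipin-2-en-1-one, via potassium dienolate 18 (not isolated)
Conditions: KN(SiMe3)2 (1.05 equiv), THF, −78 °C to rt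
Reagents that add atoms: none
Why: Kinetic α′-deprotonation of the enone (cross-conjugated dienolate, as with isophorone-type enones) and intramolecular 4-exo-tet enolate alkylation with inversion at C5 should close ring B, a known way to make cyclobutanes from cis-fused bicyclic keto sulfonates even at neopentyl carbons, with C11 fixed by the geometry of the closure.

Step 11
Reactants: 19 (4R,5S,7S,8R,10R,11R)-7,8-epoxylongipin-2-en-1-one
Product: 20 (4R,5S,7S,8S,10R,11R)-7-hydroxy-1-oxolongipin-2-en-8-yl 2-methylpropanoate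
Conditions: i-PrCO2H (solvent), NaO2CCH(CH3)2 (20 mol%), 80 °C
Reagents that add atoms: isobutyric acid (CC(C)C(=O)O)
Why: Carboxylic acid opening of the epoxide by SN2 attack at C8, the carbon remote from the quaternary C6, should invert C8 and give the trans 7-hydroxy-8-ester.

Step 12
Reactants: 20 (4R,5S,7S,8S,10R,11R)-7-hydroxy-1-oxolongipin-2-en-8-yl 2-methylpropanoate
Product: 21 (4R,5S,7S,8S,10R,11R)-1-oxo-8-(2-methylpropanoyloxy)longipin-2-en-7-yl (2Z)-2-methylbut-2-enoate
Conditions: angelic acid, 2,4,6-trichlorobenzoyl chloride, Et3N, toluene, rt; then 20, 80 °C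
Reagents that add atoms: angelic acid (C/C=C(/C)C(=O)O)
Why: Yamaguchi-type acylation through the mixed trichlorobenzoic anhydride without a nucleophilic catalyst should acylate the hindered C7 alcohol while keeping the Z geometry of the angeloyl group.

**Compound list**

1 | pent-1-en-4-yne | C#CCC=C | starting material
2 | (E)-dimethyl(2-methylpenta-1,4-dien-1-yl)alumane | C[Al](C)/C=C(\C)CC=C | intermediate
3 | (E)-4-methylhepta-3,6-dien-2-one | CC(=O)/C=C(\C)CC=C | intermediate
4 | lithium (E)-4-methylhepta-1,3,6-trien-2-olate | [Li]OC(=C)/C=C(\C)CC=C | intermediate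
5 | (E)-[(4-methylhepta-1,3,6-trien-2-yl)oxy]tri(propan-2-yl)silane | C=C(O[Si](C(C)C)(C(C)C)C(C)C)/C=C(\C)CC=C | intermediate
6 | 2,2-dimethylbut-3-enoic acid | C=CC(C)(C)C(=O)O | starting material
7 | 2,2-dimethylbut-3-enoyl chloride | C=CC(C)(C)C(=O)Cl | intermediate
8 | N-methoxy-N,2,2-trimethylbut-3-enamide | C=CC(C)(C)C(=O)N(C)OC | intermediate
9 | 3,3-dimethylhept-1-en-6-yn-4-one | C#CCC(=O)C(C)(C)C=C | intermediate
10 | 5,5-dimethylhepta-1,2,6-trien-4-one | C=C=CC(=O)C(C)(C)C=C | intermediate
11 | 1-[(1R,2S)-2-methyl-6-methylidene-2-(prop-2-en-1-yl)-4-{[tri(propan-2-yl)silyl]oxy}cyclohex-3-en-1-yl]-2,2-dimethylbut-3-en-1-one (allyl cis to acyl) | C=CC[C@@]1(C)C=C(O[Si](C(C)C)(C(C)C)C(C)C)CC(=C)[C@H]1C(=O)C(C)(C)C=C | intermediate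
12 | (4R,10S)-1-{[tri(propan-2-yl)silyl]oxy}-5,11-secolongipina-1(11),3(12),7-trien-5-one (cis-fused cyclohexene/cycloheptenone) | C1=CC[C@@]2(C)C=C(O[Si](C(C)C)(C(C)C)C(C)C)CC(=C)[C@H]2C(=O)C1(C)C | intermediate
13 | (4R,5S,10R)-1-{[tri(propan-2-yl)silyl]oxy}-5,11-secolongipina-1(11),3(12),7-trien-5-ol | C1=CC[C@@]2(C)C=C(O[Si](C(C)C)(C(C)C)C(C)C)CC(=C)[C@H]2[C@H](O)C1(C)C | intermediate
14 | (4R,5S,10S)-5-hydroxy-5,11-secolongipina-3(12),7-dien-1-one | C1=CC[C@@]2(C)CC(=O)CC(=C)[C@H]2[C@H](O)C1(C)C | intermediate
15 | (4S,5S,10S)-5-hydroxy-5,11-secolongipina-2,7-dien-1-one (OH trans to the C4–C3 bond) | C1=CC[C@@]2(C)CC(=O)C=C(C)[C@H]2[C@H](O)C1(C)C | intermediate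
16 | (4S,5S,7S,8R,10S)-7,8-epoxy-5-hydroxy-5,11-secolongipin-2-en-1-one (epoxide cis to OH) | O1[C@@H]2[C@H]1C[C@@]3(C)CC(=O)C=C(C)[C@H]3[C@H](O)C2(C)C | intermediate
17 | (4S,5S,7S,8R,10S)-7,8-epoxy-1-oxo-5,11-secolongipin-2-en-5-yl methanesulfonate | O1[C@@H]2[C@H]1C[C@@]3(C)CC(=O)C=C(C)[C@H]3[C@H](OS(C)(=O)=O)C2(C)C | intermediate
18 | potassium (4R,5S,7S,8R,10R)-7,8-epoxy-5-(methanesulfonyloxy)-5,11-secolongipina-1(11),2-dien-1-olate | O1[C@@H]2[C@H]1C[C@@]3(C)C=C(O[K])C=C(C)[C@H]3[C@H](OS(C)(=O)=O)C2(C)C | intermediate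
19 | (4R,5S,7S,8R,10R,11R)-7,8-epoxylongipin-2-en-1-one | O1[C@@H]2[C@H]1C[C@@]3(C)[C@@H]4C(=O)C=C(C)[C@H]3[C@@H]4C2(C)C | intermediate
20 | (4R,5S,7S,8S,10R,11R)-7-hydroxy-1-oxolongipin-2-en-8-yl 2-methylpropanoate | O[C@@H]1[C@@H](OC(=O)C(C)C)C[C@@]2(C)[C@@H]3C(=O)C=C(C)[C@H]2[C@@H]3C1(C)C | intermediate
21 | (4R,5S,7S,8S,10R,11R)-1-oxo-8-(2-methylpropanoyloxy)longipin-2-en-7-yl (2Z)-2-methylbut-2-enoate | C/C=C(/C)C(=O)O[C@@H]1[C@@H](OC(=O)C(C)C)C[C@@]2(C)[C@@H]3C(=O)C=C(C)[C@H]2[C@@H]3C1(C)C | target

Total step count: 12. Longest linear sequence: 10 steps (steps 1, 2, 5 to 12; the branch through steps 3 and 4 is equally long).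

**Steps most likely to fail**

Step 5. The cycloaddition may stall after the first C–C bond or lose facial control, because ring closure has to create the quaternary C10 next to the acyl-bearing C4. The fallback sets out from 5 and 10 and comes back at 11, and it makes the two bonds in separate operations. A Mukaiyama–Michael addition of 5 to the central allene carbon of 10 (Me3SiOTf cat., CH2Cl2, −78 °C, with silyl transfer) should give the open-chain silyl dienol ether (4Z,9E)-3,3,10-trimethyl-6-methylidene-4-{[tri(propan-2-yl)silyl]oxy}trideca-1,4,9,12-tetraen-8-one F1. A separate 6-endo-trig intramolecular Mukaiyama–Michael closure of F1 onto its β,β-disubstituted enone, run at higher temperature with the diphenylprolinol-derived oxazaborolidinium of whichever handedness delivers the (1R,2S) isomer here, should then give 11.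

Step 7. Thermodynamic control in the dissolving-metal reduction may be incomplete (alcohol cis to the C4–C3 bond), or the base may conjugate the β,γ-unsaturated ketone before it is reduced. The fallback sets out from 12 and comes back at 15. Reduction from the convex face with K[BH(s-Bu)3] (THF, −78 °C) should give the C5-epimeric (4R,5R,10R) silyl enol ether alcohol F2. The same acid treatment should convert it, through the (4R,5R,10S) exo-methylene hydroxy ketone F3, into the (4S,5R,10S) hydroxy enone F4. Mitsunobu inversion of F4 (4-nitrobenzoic acid, PPh3, diisopropyl azodicarboxylate) should give the (4S,5S,10S) 4-nitrobenzoate F5, and methanolysis (K2CO3, MeOH) releases 15.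

Step 10. The 4-exo-tet closure at the neopentyl C5 may be slow enough for the kinetic α′-enolate to equilibrate to the extended dienolate (alkylation at C2) or for the mesylate to be lost by elimination. The fallback sets out from 17 and comes back at 19, and it separates deprotonation from bond formation. LiN(iPr)2 with Me3SiCl present (THF, −78 °C) should trap the kinetic enolate as the (4R,5S,7S,8R,10R) 1-trimethylsilyloxy-1(11),2-diene mesylate F6. Bu4N[Ph3SiF2] (THF, 0 °C to rt) then releases the regiodefined enolate without external base, so that only alkylation at C11 can follow, giving 19.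

Further compounds
F1 | step 5 | (4Z,9E)-3,3,10-trimethyl-6-methylidene-4-{[tri(propan-2-yl)silyl]oxy}trideca-1,4,9,12-tetraen-8-one | C=CC/C(C)=C/C(=O)CC(=C)/C=C(\O[Si](C(C)C)(C(C)C)C(C)C)C(C)(C)C=C
F2 | step 7 | (4R,5R,10R)-1-{[tri(propan-2-yl)silyl]oxy}-5,11-secolongipina-1(11),3(12),7-trien-5-ol | C1=CC[C@@]2(C)C=C(O[Si](C(C)C)(C(C)C)C(C)C)CC(=C)[C@H]2[C@@H](O)C1(C)C
F3 | step 7 | (4R,5R,10S)-5-hydroxy-5,11-secolongipina-3(12),7-dien-1-one | C1=CC[C@@]2(C)CC(=O)CC(=C)[C@H]2[C@@H](O)C1(C)C
F4 | step 7 | (4S,5R,10S)-5-hydroxy-5,11-secolongipina-2,7-dien-1-one | C1=CC[C@@]2(C)CC(=O)C=C(C)[C@H]2[C@@H](O)C1(C)C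
F5 | step 7 | (4S,5S,10S)-1-oxo-5,11-secolongipina-2,7-dien-5-yl 4-nitrobenzoate | C1=CC[C@@]2(C)CC(=O)C=C(C)[C@H]2[C@H](OC(=O)c3ccc(cc3)[N+](=O)[O-])C1(C)C
F6 | step 10 | (4R,5S,7S,8R,10R)-7,8-epoxy-1-(trimethylsilyloxy)-5,11-secolongipina-1(11),2-dien-5-yl methanesulfonate | O1[C@@H]2[C@H]1C[C@@]3(C)C=C(O[Si](C)(C)C)C=C(C)[C@H]3[C@H](OS(C)(=O)=O)C2(C)C
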